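Readings and results come from a simulation on assumed constants; noise was put on by code.

Slowness of the substrate opened the meeting: after 4.00 min at 6 °C, Wednesday's flask still held 31.1% of it.

| flask | substrate | partner | protic impurity | temperature | remark | time |
|---|---|---|---|---|---|---|
| Thursday's | 0.32 M | 0.288 M | 0.32 M | −5 °C | run made earlier |  |
| Wednesday's | 0.16 M | 0.288 M | 0.32 M | 6 °C | run made earlier |  |
| Monday's | 0.24 M | 0.288 M | 0.32 M | −5 °C | run made earlier |  |
| Tuesday's | 0.32 M | 0.14 M | 0.32 M | 6 °C | run made earlier |  |
| west | 0.32 M (fed, over 3.0 min) | 0.288 M | 0.320 M |  | the addition at −40 °C, then warmed to 0 °C; the feed brings no volume worth counting | 5.0 min |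
| east | 0.32 M | 0.288 M (fed, over 3.0 min) | 0.320 M | 0 °C | all else is in the flask from the start; the feed brings no volume worth counting | 5.0 min |
| south | 0.32 M (fed, over 3.0 min) | 0.288 M | 0.320 M | 0 °C | all else is in the flask from the start; the feed brings no volume worth counting | 5.0 min |
| north-east | 0.32 M | 0.288 M | 0.320 M |  | everything together at the start at −40 °C, warmed to 0 °C at 3.0 min | 5.0 min |

| run | time / min | target / % | substrate / % |
|---|---|---|---|
| Thursday's | 0.833 | 1.1 | 93.3 |
| Thursday's | 1.50 | 2.2 | 88.4 |
| Thursday's | 2.50 | 5.0 | 81.7 |
| Thursday's | 3.00 | 6.0 | 78.3 |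
| Wednesday's | 1.00 | 8.1 | 74.4 |
| Wednesday's | 2.00 | 16.2 | 56.1 |
| Wednesday's | 3.00 | 22.5 | 41.8 |
| Wednesday's | 4.00 | 27.8 | 31.1 |
| Monday's | 0.500 | 0.7 | 95.7 |
| Monday's | 1.33 | 2.3 | 89.5 |
| Monday's | 2.50 | 5.0 | 81.1 |
| Monday's | 4.00 | 8.1 | 71.8 |
| Tuesday's | 0.500 | 1.7 | 86.5 |
| Tuesday's | 1.33 | 5.6 | 67.6 |
| Tuesday's | 2.50 | 9.5 | 48.6 |
| Tuesday's | 4.00 | 12.3 | 30.9 |

(scatter of a reading: 0.3 percentage points)

- the earlier runs were read with a standard deviation of 0.3 percentage points
- what may be going on: substrate -> intermediate; partner + intermediate -> target; substrate -> decomposition product; partner + protic impurity -> quenched reagent; target <-> isomer of the product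

- the flask with the highest amount of target, in percent of the substrate charged ("all alike" if they lie within 1.5 percentage points) (west / east / south / north-east / all alike)
- final target, as a percentage of the substrate charged, in west
- final target, as a percentage of the substrate charged, in east
- final target, as a percentage of the substrate charged, in south
- final target, as a percentage of the substrate charged, in north-east

I reported that the substrate's loss looks first order. Thursday's and Monday's runs differ in substrate charge, yet read 81.7% and 81.1% at 2.50 min. Wednesday's and Tuesday's differ in both charges, yet read 31.1% and 30.9% at 4.00 min. So I took one rate constant, k, per temperature. Thursday's run gives 0.0815 min⁻¹ at −5 °C, and Wednesday's gives 0.292 min⁻¹ at 6 °C. The flasks' 0 °C lies near the middle of these temperatures, so I took the geometric mean, 0.154 min⁻¹.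

I proposed carrying one quantity: τ = 6.48 min, the opening time, meaning the mean life of substrate at 0 °C. The rule is that substrate left equals exp(−warm minutes/τ). Substrate still unopened has not become target. The span of 5.0 min is shorter than τ, so by my reckoning east keeps 46.2% of its substrate.

West and north-east are warm for 2.00 min. I counted their minutes at −40 °C as zero, since k is already 3.58 times lower at −5 °C than at 6 °C. They keep 73.4%. My reckoning gives the substrate opened, not a target figure: about 53.8% in east and 26.6% in west. A colleague added that partner, the limiting reagent, is also consumed by protic impurity.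

The forecast's author named east as best, with 17%, then south at 11.5%, west at 6% and north-east at 6%. The stated ground was: “East holds the substrate from the start and doses partner gradually”.

The flasks gave 7.40% in west, 18.2% in east, 10.8% in south and 7.44% in north-east, and east led.

    substrate → intermediate (k = 0.00247 s⁻¹, Ea = 72.0 kJ mol⁻¹)
    partner + intermediate → target (k = 0.0423 L mol⁻¹ s⁻¹, Ea = 62.0 kJ mol⁻¹)
    substrate → decomposition product (k = 1.10 × 10⁻⁶ s⁻¹, Ea = 97.0 kJ mol⁻¹)
    partner + protic impurity → quenched reagent (k = 0.0152 L mol⁻¹ s⁻¹, Ea = 46.0 kJ mol⁻¹)
    target ⇌ isomer of the product (K = 0.740, k = 0.00745 s⁻¹, Ea = 78.0 kJ mol⁻¹, ΔH = −39.0 kJ mol⁻¹)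
    (constants at 0 °C)

West held 99.9% of its substrate and 97.4% of its partner when the cold ended at 3.00 min, and in the 2.00 min after that substrate fell to 74%, against 73.4% from τ, while intermediate rose to 16.2%. East was warm throughout, and its partner, fed in, averaged 0.101 M over the first 3.0 min while substrate opened; at 5.00 min substrate stood at 48%, against 46.2% from τ, and target at 18.2%.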